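**Retrosynthetic overview**

- The route rests on the benzoate ring: C1 carries CO2Me, C2 OH, C3 prenyl, C4 OH, C5 prenyl and C6 the 2-(4-hydroxyphenyl)ethyl chain. The oxygenated carbons alternate as in a folded tetraketide (ester carbon–C1–C2–C3–C4–C5–C6–CH2CH2Ar), and each prenyl sits on a carbon flanked by two former carbonyl carbons.
- Disconnecting C1–C6 (aldol, dehydration) opens the ring to a methyl 3,5,7-trioxo ester, which is carried in masked form as diketo-dioxinone 11 plus methanol.
- The C5–C6 bond of 11 comes from the dianion of keto-dioxinone 6 and acyl imidazolide 10; the C3–C4 bond of 6 comes from the dienolate of prenylated dioxinone 3 and acid chloride 5.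
- Only one ring is built: the benzoate ring, in step 7, with both prenyl groups already in place as C-alkyl groups of the chain. The dioxinone and the phenol ring are purchased, and the phenol is unmasked last.

Key step: step 7

Remark: the prenyl-bearing CH carbons of 6, 11, 13 and 14 and the sp3 ring carbons of 15 are enolizable; they are carried as mixtures of stereoisomers and tautomers (keto forms drawn) and all disappear on aromatization. The target has no stereocentre.

**Route**

Step 1
Reactants: 1 2,2,6-trimethyl-4H-1,3-dioxin-4-one; 2 prenyl bromide (1-bromo-3-methylbut-2-ene)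
Product: 3 2,2-dimethyl-6-(4-methylpent-3-enyl)-4H-1,3-dioxin-4-one
Conditions: LiN(iPr)2, THF, −78 °C; DMPU, then 2, −78 → −20 °C
Reagents that add atoms: none
Why: Kinetic deprotonation of the 6-methyl group gives the lithium dienolate, which in the presence of DMPU should be alkylated at the exocyclic γ-carbon by the primary allylic bromide (vinylogous enolate SN2 alkylation).

Step 2
Reactants: 4 5-methylhex-4-enoic acid
Product: 5 5-methylhex-4-enoyl chloride
Conditions: (COCl)2, cat. DMF, CH2Cl2, 0 °C → rt; concentrate, use crude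
Reagents that add atoms: oxalyl chloride, ClC(=O)C(=O)Cl
Why: Vilsmeier-type activation of the acid gives the acyl chloride under cold, short conditions that the remote trisubstituted alkene should tolerate.

Step 3
Reactants: 3 2,2-dimethyl-6-(4-methylpent-3-enyl)-4H-1,3-dioxin-4-one; 5 5-methylhex-4-enoyl chloride
Product: 6 2,2-dimethyl-6-(2,10-dimethyl-6-oxoundeca-2,9-dien-5-yl)-4H-1,3-dioxin-4-one
Conditions: 3 (2 equiv), LiN(SiMe3)2 (2 equiv), THF, −78 °C; 5 (1 equiv), −78 °C; aq. NH4Cl; recover excess 3
Reagents that add atoms: none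
Why: Vinylogous Claisen-type C-acylation, in which the lithium dienolate of 3 attacks the acid chloride through its γ-carbon and the second equivalent of dienolate absorbs the proton of the more acidic product; the new CH is enolizable and left unassigned.

Step 4
Reactants: 7 3-(4-hydroxyphenyl)propanoic acid
Product: 9 3-[4-(triisopropylsilyloxy)phenyl]propanoic acid, via bis-silylated acid 8 (not isolated)
Conditions: iPr3SiCl (2.2 equiv), imidazole, DMF, rt; then K2CO3, THF–H2O, rt; aq. HCl to pH 3–4
Reagents that add atoms: triisopropylsilyl chloride, CC(C)[Si](Cl)(C(C)C)C(C)C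
Why: Imidazole-promoted silylation caps phenol and acid alike, and mild carbonate hydrolysis should then cleave only the much more labile silyl ester (selective silyl ester solvolysis beside an aryl triisopropylsilyl ether).

Step 5
Reactants: 9 3-[4-(triisopropylsilyloxy)phenyl]propanoic acid
Product: 10 1-{3-[4-(triisopropylsilyloxy)phenyl]propanoyl}-1H-imidazole
Conditions: 1,1'-carbonyldiimidazole, CH2Cl2, rt; brief cold H2O wash, dry
Reagents that add atoms: 1,1'-carbonyldiimidazole, O=C(n1ccnc1)n1ccnc1
Why: Staab acyl imidazole formation with loss of CO2 and imidazole gives an acyl donor suited to enolate acylation, and the wash removes the N–H imidazole that would otherwise quench the dianion of the next step.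

Step 6
Reactants: 6 2,2-dimethyl-6-(2,10-dimethyl-6-oxoundeca-2,9-dien-5-yl)-4H-1,3-dioxin-4-one; 10 1-{3-[4-(triisopropylsilyloxy)phenyl]propanoyl}-1H-imidazole
Product: 11 2,2-dimethyl-6-{2-methyl-7-(3-methylbut-2-enyl)-6,8-dioxo-10-[4-(triisopropylsilyloxy)phenyl]dec-2-en-5-yl}-4H-1,3-dioxin-4-one
Conditions: LiN(iPr)2 (2.2 equiv), THF, −78 → −40 °C; 10 (1.0 equiv), −78 → −20 °C; aq. NH4Cl
Reagents that add atoms: none
Why: Dianion Claisen condensation, in which double deprotonation of 6 (first the doubly activated CH, then the α′-CH2, the only other acidic site) gives a dianion whose terminal carbanion is acylated by the imidazolide, the product being held as its enolate until the quench; the new CH is enolizable and left unassigned.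

Step 7
Reactants: 11 2,2-dimethyl-6-{2-methyl-7-(3-methylbut-2-enyl)-6,8-dioxo-10-[4-(triisopropylsilyloxy)phenyl]dec-2-en-5-yl}-4H-1,3-dioxin-4-one; 12 methanol
Product: 16 methyl 2,4-dihydroxy-3,5-bis(3-methylbut-2-enyl)-6-{2-[4-(triisopropylsilyloxy)phenyl]ethyl}benzoate, via acylketene 13 (not isolated), via triketo ester 14 (not isolated), via aldol adduct 15 (not isolated)
Conditions: 12 (10 equiv), PhMe, 110 °C, sealed tube; cool, then Cs2CO3, MeOH, rt; AcOH
Reagents that add atoms: none
Why: Heating drives a retro-[4+2] loss of acetone from the dioxinone to acylketene 13, which methanol captures as the β-keto ester 14. Cs2CO3 then deprotonates the C1 methylene, and its enolate adds to the C6 ketone in a 6-(enolexo)-exo-trig aldol that forms the C1–C6 bond and closes the carbocycle (15); E1cB loss of water and enolization of the C2 and C4 ketones then give the benzene ring. The closest known reaction type is the thermolysis of diketo-dioxinones with an alcohol followed by base-mediated aldol aromatization to resorcylate esters. No stereocentre remains in the product, since the transient centres at C1, C3, C5 and C6 vanish on aromatization. The step needs the C1-to-C6 aldol to win over Claisen attack of C5 on the ester, an aldol from the side-chain methylene onto C2, and capture of the ketene by an enol oxygen to give a pyranone. This is secured because C1 is the only unsubstituted, doubly activated methylene, carbonate cannot deprotonate the singly activated side-chain CH2, a ketone is a better acceptor than the ester, closure from C5 would give a quaternary carbon that cannot aromatize, and excess methanol outruns the intramolecular capture.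

Step 8
Reactants: 16 methyl 2,4-dihydroxy-3,5-bis(3-methylbut-2-enyl)-6-{2-[4-(triisopropylsilyloxy)phenyl]ethyl}benzoate
Product: 17 methyl 2,4-dihydroxy-6-[2-(4-hydroxyphenyl)ethyl]-3,5-bis(3-methylbut-2-enyl)benzoate
Conditions: Bu4NF, AcOH, THF, 0 °C → rt
Reagents that add atoms: none
Why: Fluoride-mediated cleavage of the aryl silyl ether, buffered with acetic acid so that the phenoxide is protonated at once, should leave the ester, the prenyl groups and the resorcinol untouched.

**Compound list**

1 | 2,2,6-trimethyl-4H-1,3-dioxin-4-one | CC1=CC(=O)OC(C)(C)O1 | starting material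
2 | prenyl bromide (1-bromo-3-methylbut-2-ene) | CC(C)=CCBr | starting material
3 | 2,2-dimethyl-6-(4-methylpent-3-enyl)-4H-1,3-dioxin-4-one | CC1(C)OC(=O)C=C(O1)CCC=C(C)C | intermediate
4 | 5-methylhex-4-enoic acid | CC(C)=CCCC(=O)O | starting material
5 | 5-methylhex-4-enoyl chloride | CC(C)=CCCC(=O)Cl | intermediate
6 | 2,2-dimethyl-6-(2,10-dimethyl-6-oxoundeca-2,9-dien-5-yl)-4H-1,3-dioxin-4-one (racemic, enolizable CH) | CC1(C)OC(=O)C=C(O1)C(CC=C(C)C)C(=O)CCC=C(C)C | intermediate
7 | 3-(4-hydroxyphenyl)propanoic acid | OC(=O)CCc1ccc(O)cc1 | starting material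
8 | triisopropylsilyl 3-[4-(triisopropylsilyloxy)phenyl]propanoate (bis-silylated acid) | CC(C)[Si](OC(=O)CCc1ccc(O[Si](C(C)C)(C(C)C)C(C)C)cc1)(C(C)C)C(C)C | intermediate
9 | 3-[4-(triisopropylsilyloxy)phenyl]propanoic acid | OC(=O)CCc1ccc(O[Si](C(C)C)(C(C)C)C(C)C)cc1 | intermediate
10 | 1-{3-[4-(triisopropylsilyloxy)phenyl]propanoyl}-1H-imidazole | O=C(CCc1ccc(O[Si](C(C)C)(C(C)C)C(C)C)cc1)n1ccnc1 | intermediate
11 | 2,2-dimethyl-6-{2-methyl-7-(3-methylbut-2-enyl)-6,8-dioxo-10-[4-(triisopropylsilyloxy)phenyl]dec-2-en-5-yl}-4H-1,3-dioxin-4-one (keto form, stereoisomer mixture) | CC1(C)OC(=O)C=C(O1)C(CC=C(C)C)C(=O)C(CC=C(C)C)C(=O)CCc1ccc(O[Si](C(C)C)(C(C)C)C(C)C)cc1 | intermediate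
12 | methanol | CO | starting material
13 | 4,6-bis(3-methylbut-2-enyl)-9-[4-(triisopropylsilyloxy)phenyl]non-1-ene-1,3,5,7-tetrone (acylketene) | O=C=CC(=O)C(CC=C(C)C)C(=O)C(CC=C(C)C)C(=O)CCc1ccc(O[Si](C(C)C)(C(C)C)C(C)C)cc1 | intermediate
14 | methyl 4,6-bis(3-methylbut-2-enyl)-3,5,7-trioxo-9-[4-(triisopropylsilyloxy)phenyl]nonanoate (triketo ester, keto form) | COC(=O)CC(=O)C(CC=C(C)C)C(=O)C(CC=C(C)C)C(=O)CCc1ccc(O[Si](C(C)C)(C(C)C)C(C)C)cc1 | intermediate
15 | methyl 2-hydroxy-3,5-bis(3-methylbut-2-enyl)-4,6-dioxo-2-{2-[4-(triisopropylsilyloxy)phenyl]ethyl}cyclohexane-1-carboxylate (aldol adduct, stereoisomer mixture) | COC(=O)C1C(=O)C(CC=C(C)C)C(=O)C(CC=C(C)C)C1(O)CCc1ccc(O[Si](C(C)C)(C(C)C)C(C)C)cc1 | intermediate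
16 | methyl 2,4-dihydroxy-3,5-bis(3-methylbut-2-enyl)-6-{2-[4-(triisopropylsilyloxy)phenyl]ethyl}benzoate | COC(=O)c1c(O)c(CC=C(C)C)c(O)c(CC=C(C)C)c1CCc1ccc(O[Si](C(C)C)(C(C)C)C(C)C)cc1 | intermediate
17 | methyl 2,4-dihydroxy-6-[2-(4-hydroxyphenyl)ethyl]-3,5-bis(3-methylbut-2-enyl)benzoate | COC(=O)c1c(O)c(CC=C(C)C)c(O)c(CC=C(C)C)c1CCc1ccc(O)cc1 | target

**Step count**

Total: 8 steps. Longest linear sequence: 5 steps (1 → 3 → 6 → 11 → 16 → 17, or equally 7 → 9 → 10 → 11 → 16 → 17).

**Steps most likely to fail**

1. Step 7. The acylketene may be captured internally by an enol oxygen to give a pyranone, methoxide may cleave the 2-alkyl-1,3-diketone units by retro-Claisen before the ring closes, or the aldol adduct may dehydrate incompletely. Partial loss of the silyl ether under carbonate in methanol would do no harm, since it gives 17 directly. The fallback sets out from 11 and avoids both the ketene and methoxide during ring formation. Treating 11 with Cs2CO3 in THF at room temperature, without alcohol or heating, should form the dienolate of the intact dioxinone; its ring α-carbon adds to the terminal ketone and dehydration gives the acetonide-protected resorcylate 7-hydroxy-2,2-dimethyl-6,8-bis(3-methylbut-2-enyl)-5-{2-[4-(triisopropylsilyloxy)phenyl]ethyl}-4H-benzo[d][1,3]dioxin-4-one F1. Opening F1 with NaOMe in methanol 12 and THF should then deliver the methyl ester and return to the route at 16.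

2. Step 6. The secondary terminal carbanion of the dianion is hindered and may acylate slowly, proton transfer from the more acidic product may stall conversion, or acylation may occur on oxygen. The fallback sets out from 10 and 6 and replaces the Claisen condensation by aldol addition and oxidation. Reduction of 10 with iBu2AlH in CH2Cl2 at −78 °C should give 3-[4-(triisopropylsilyloxy)phenyl]propanal F2. The dianion of 6 (LiN(iPr)2, THF, −78 °C) should add to F2 without generating an acidic product, giving the β-hydroxy ketone 6-{8-hydroxy-2-methyl-7-(3-methylbut-2-enyl)-6-oxo-10-[4-(triisopropylsilyloxy)phenyl]dec-2-en-5-yl}-2,2-dimethyl-4H-1,3-dioxin-4-one F3. Oxidation of F3 with Dess–Martin periodinane buffered with NaHCO3 should return to the route at 11.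

3. Step 3. The γ-substituted dienolate may acylate at the ring α-carbon or on oxygen instead of the γ-carbon, and proton exchange with the product may consume dienolate. The fallback sets out from 5 and 3 and uses a vinylogous aldol addition followed by oxidation. Reduction of 5 with LiAlH(OtBu)3 in THF at −78 °C should give 5-methylhex-4-enal F4. The lithium dienolate of 3 (LiN(iPr)2, THF, −78 °C) should add to F4 through its γ-carbon to give 6-(6-hydroxy-2,10-dimethylundeca-2,9-dien-5-yl)-2,2-dimethyl-4H-1,3-dioxin-4-one F5. Oxidation of F5 with Dess–Martin periodinane should return to the route at 6.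

**Further compounds**

F1 | step 7 | 7-hydroxy-2,2-dimethyl-6,8-bis(3-methylbut-2-enyl)-5-{2-[4-(triisopropylsilyloxy)phenyl]ethyl}-4H-benzo[d][1,3]dioxin-4-one | CC1(C)OC(=O)c2c(O1)c(CC=C(C)C)c(O)c(CC=C(C)C)c2CCc1ccc(O[Si](C(C)C)(C(C)C)C(C)C)cc1
F2 | step 6 | 3-[4-(triisopropylsilyloxy)phenyl]propanal | O=CCCc1ccc(O[Si](C(C)C)(C(C)C)C(C)C)cc1
F3 | step 6 | 6-{8-hydroxy-2-methyl-7-(3-methylbut-2-enyl)-6-oxo-10-[4-(triisopropylsilyloxy)phenyl]dec-2-en-5-yl}-2,2-dimethyl-4H-1,3-dioxin-4-one (stereoisomer mixture) | CC1(C)OC(=O)C=C(O1)C(CC=C(C)C)C(=O)C(CC=C(C)C)C(O)CCc1ccc(O[Si](C(C)C)(C(C)C)C(C)C)cc1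
F4 | step 3 | 5-methylhex-4-enal | CC(C)=CCCC=O
F5 | step 3 | 6-(6-hydroxy-2,10-dimethylundeca-2,9-dien-5-yl)-2,2-dimethyl-4H-1,3-dioxin-4-one (stereoisomer mixture) | CC1(C)OC(=O)C=C(O1)C(CC=C(C)C)C(O)CCC=C(C)C
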